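## Retrosynthetic overview

1. Bought rings: both arene rings come with (E)-3,4,5-trimethoxycinnamic acid 1, both dihydropyridinone rings with 5,6-dihydropyridin-2(1H)-one 2. The cyclobutane is the only ring that is made, and it is made last.
2. Imide N–C(O) disconnection: 1, activated in the flask as acid chloride 3, N-acylates 2 to give the monomer piplartine 4.
3. Cyclobutane disconnection (both ring C–C bonds at once): target 5 ⇒ 2 × 4, a head-to-tail [2+2] photodimerisation of the cinnamoyl C=C bonds inside the crystal of 4. This is the same light-driven dimerisation of piplartine by which the plant is presumed to form the alkaloid.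
4. The E geometry of 4 and a centrosymmetric stacked pair fix all four stereocentres in that one step; there are no protecting groups and no redox steps.

Assumption: the target has a centre of inversion (1α,2α,3β,4β, α-truxillic type), so it is achiral; the four descriptors in the SMILES define relative configuration only, and "single enantiomer" is read as "this single diastereomer".

## Route

Step 1
Reactants: 1 (E)-3,4,5-trimethoxycinnamic acid; 2 5,6-dihydropyridin-2(1H)-one
Product: 4 piplartine ((E)-1-[3-(3,4,5-trimethoxyphenyl)prop-2-enoyl]-5,6-dihydropyridin-2(1H)-one), via 3,4,5-trimethoxycinnamoyl chloride 3 (not isolated)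
Conditions: (COCl)2 (1.05 equiv), DMF (cat.), CH2Cl2, 0 °C → rt, 2 h; then 2 (1.1 equiv), Et3N (3 equiv), DMAP (0.1 equiv), 0 °C → rt, same flask
Reagents that add atoms: oxalyl chloride, O=C(Cl)C(Cl)=O (gives only the Cl of intermediate 3; none of its atoms stays in 4)
Why: Vilsmeier-catalysed acid chloride formation followed by DMAP-assisted N-acylation of the lactam (imide formation); no stereocentre is formed, and the E-cinnamoyl unit has no α-hydrogen, so it can neither form a ketene nor isomerise.

Step 2
Reactants: 4 piplartine (two molecules)
Product: 5 piplartine-dimer A, 1,1'-{[(1α,2α,3β,4β)-2,4-bis(3,4,5-trimethoxyphenyl)cyclobutane-1,3-diyl]dicarbonyl}bis(5,6-dihydropyridin-2(1H)-one). C1 and C3 carry the acyl-dihydropyridinone groups, C2 and C4 the aryl groups; the substituents at C1 and C2 are on the upper face, those at C3 and C4 on the lower face; centrosymmetric, achiral.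
Conditions: recryst. 4 (EtOAc–hexane; crystal form with parallel C=C pairs ≤ 4.2 Å checked by X-ray); microcrystals as stirred suspension in H2O, hν (350 nm, Pyrex), N2, 10–15 °C, 24–48 h
Reagents that add atoms: none
Why: Proposed new method: a lattice-controlled (topochemical) [2+2] photodimerisation, whose closest known reaction type is the solid-state conversion of α-packed trans-cinnamic acids and cinnamamides into α-truxillic derivatives (Schmidt rule); the flat push–pull imide 4 is expected to stack as centrosymmetric antiparallel pairs (electron-rich trimethoxyphenyl over the electron-poor acyl imide), which places the two cinnamoyl C=C bonds parallel, head-to-tail and within about 4 Å, so that excitation closes both new σ-bonds by least motion inside one pair, each former E-alkene keeps its trans aryl/acyl relation, the two new bonds carry cis substituents, and the inversion centre of the pair becomes that of the product, which sets all four stereocentres (1α,2α,3β,4β) at once, while the lattice blocks E/Z isomerisation and keeps the ring enones out of reach, and 5, lacking the cinnamoyl chromophore, no longer absorbs at 350 nm and is not cleaved back.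

## Compound list

1 | (E)-3-(3,4,5-trimethoxyphenyl)prop-2-enoic acid (3,4,5-trimethoxycinnamic acid) | COc1cc(/C=C/C(=O)O)cc(OC)c1OC | starting material
2 | 5,6-dihydropyridin-2(1H)-one | O=C1C=CCCN1 | starting material
3 | (E)-3-(3,4,5-trimethoxyphenyl)prop-2-enoyl chloride | COc1cc(/C=C/C(=O)Cl)cc(OC)c1OC | intermediate (not isolated)
4 | piplartine, (E)-1-[3-(3,4,5-trimethoxyphenyl)prop-2-enoyl]-5,6-dihydropyridin-2(1H)-one | COc1cc(/C=C/C(=O)N2CCC=CC2=O)cc(OC)c1OC | intermediate
5 | piplartine-dimer A (1α,2α,3β,4β; achiral) | COc1cc([C@H]2[C@H](C(=O)N3CCC=CC3=O)[C@H](c3cc(OC)c(OC)c(OC)c3)[C@H]2C(=O)N2CCC=CC2=O)cc(OC)c1OC | target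

## Step count and risks

Total step count: 2. Longest linear sequence: 2.

The route has only two steps, so the three entries below are the two independent ways in which step 2 can fail, followed by step 1.

**1. Step 2, first way to fail: the crystal form of 4 is photoinert, or the ring enone takes part.** This happens if the C=C pairs are further apart than about 4.2 Å or not parallel. The fallback sets out from 1 and comes back to the route at 5. The cycloaddition is moved to the acid stage, where the cinnamoyl unit is the only chromophore and centrosymmetric stacking is common for alkoxycinnamic acids. Crystalline 1 is irradiated as a solid (Pyrex, aqueous slurry) to give the α-truxillic diacid F1. Oxalyl chloride with catalytic DMF in CH2Cl2 converts it into the bis(acid chloride) F2. F2 is added at −78 °C in THF to the lithium lactamate F3, made from 2 and LiHMDS; no amine base is used, so that no ketene can form and epimerise the cyclobutane α-carbons. Double N-acylation gives 5.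

**2. Step 2, second way to fail: neither 4 nor 1 offers a head-to-tail reactive lattice.** Head-to-head packing would give the truxinic skeleton, and other packings nothing. The fallback sets out from 1 and comes back at 5, and it gives up lattice control altogether. 1 is esterified (MeOH, cat. H2SO4, reflux) to the methyl cinnamate F4. F4 is irradiated in CH2Cl2 (0.3 M, Pyrex) with BF3·OEt2 (0.5 equiv). This uses the solution photodimerisation of Lewis-acid-complexed cinnamic esters, in which the excited complex pairs head-to-tail with a free ester and the α-truxillate is reported as the main dimer. Chromatography gives the dimethyl α-truxillate F5. Hydrolysis with aqueous HCl–dioxane at 90 °C (acidic, so the α-carbons are not epimerised) gives the α-truxillic diacid F1. F1 is then taken through the bis(acid chloride) F2 and the lithium lactamate F3 to 5 as in the first fallback.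

**3. Step 1: N-acylation of 2 gives low conversion or oligomers.** 2 is a weak N–H nucleophile and a Michael acceptor towards amine bases. The fallback sets out from 3 (made from 1 as in step 1) and comes back at 4. The robust saturated lactam is acylated and the ring C=C is introduced afterwards. 3 is heated with commercial piperidin-2-one (O=C1CCCCN1), Et3N and DMAP in toluene at 80 °C to give the saturated imide F6. LiHMDS (THF, −78 °C) removes the only enolisable proton (lactam C3–H) to give the lithium enolate F7. PhSeBr traps it as the α-phenylselanyl imide F8. H2O2 (CH2Cl2, pyridine, 0 °C) oxidises this to the selenoxide F9, which undergoes syn-elimination towards C4–H, the only β-hydrogen available, to give 4.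

## Further compounds

F1 | step 2 | (1α,2α,3β,4β)-2,4-bis(3,4,5-trimethoxyphenyl)cyclobutane-1,3-dicarboxylic acid | COc1cc([C@H]2[C@H](C(=O)O)[C@H](c3cc(OC)c(OC)c(OC)c3)[C@H]2C(=O)O)cc(OC)c1OC
F2 | step 2 | (1α,2α,3β,4β)-2,4-bis(3,4,5-trimethoxyphenyl)cyclobutane-1,3-dicarbonyl dichloride | COc1cc([C@H]2[C@H](C(=O)Cl)[C@H](c3cc(OC)c(OC)c(OC)c3)[C@H]2C(=O)Cl)cc(OC)c1OC
F3 | step 2 | lithium salt of 2 (lithium 6-oxo-3,6-dihydro-2H-pyridin-1-ide) | [Li+].O=C1C=CCC[N-]1
F4 | step 2 | methyl (E)-3-(3,4,5-trimethoxyphenyl)prop-2-enoate | COc1cc(/C=C/C(=O)OC)cc(OC)c1OC
F5 | step 2 | dimethyl (1α,2α,3β,4β)-2,4-bis(3,4,5-trimethoxyphenyl)cyclobutane-1,3-dicarboxylate | COc1cc([C@H]2[C@H](C(=O)OC)[C@H](c3cc(OC)c(OC)c(OC)c3)[C@H]2C(=O)OC)cc(OC)c1OC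
F6 | step 1 | (E)-1-[3-(3,4,5-trimethoxyphenyl)prop-2-enoyl]piperidin-2-one | COc1cc(/C=C/C(=O)N2CCCCC2=O)cc(OC)c1OC
F7 | step 1 | lithium enolate of F6 (deprotonated at lactam C3) | COc1cc(/C=C/C(=O)N2CCCC=C2[O-])cc(OC)c1OC.[Li+]
F8 | step 1 | (E)-3-(phenylselanyl)-1-[3-(3,4,5-trimethoxyphenyl)prop-2-enoyl]piperidin-2-one (racemic) | COc1cc(/C=C/C(=O)N2CCCC([Se]c3ccccc3)C2=O)cc(OC)c1OC
F9 | step 1 | selenoxide of F8 (diastereomer mixture) | COc1cc(/C=C/C(=O)N2CCCC([Se](=O)c3ccccc3)C2=O)cc(OC)c1OC
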